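## Structural features

The target is an unsymmetrical ester-linked dimer of two C15 bicycles, each a cyclohexane (ring A, C1–C6) trans-fused through C5–C6 to a seven-membered unsaturated lactone (C5–C7(=O)–O8–C9H2–C10=C11H–C6) that carries the C12 carboxyl on C10. The C12 carboxyl of unit A is esterified with the primary C13′ oxygen of unit B, so that unit A keeps a free C4/C13 diol and unit B a free C12′ acid and the tertiary C4′ hydroxyl. Each unit has four contiguous stereocentres: the quaternary carbinol C4 (C13 cis to C7, hydroxyl trans), then C5, C6 and C1, with C7, C11 and isopropyl all-trans and equatorial. Unit A is 1R,4S,5S,6S and unit B 1S,4R,5R,6R, so the cores are mirror images and each has to be made in its own enantiomeric series. The seven-membered lactone lies 1,4 to the cis C13 hydroxyl, so acid or base can contract it to the cis-fused γ-lactone. The 2-(acyloxymethyl)enoate is an allylic ester open to SN2′ attack and to ionisation by zerovalent palladium, and neither the enoate nor a vinyl group survives hydrogenation. The real difficulty is the quaternary carbinol flanked by three tertiary centres, the closure of the seven-membered lactone against the γ-lactone sink, and the supply of both antipodes with orthogonal masking. The key step uses the fact that C4 is para to C1 in ring A: a 4-substituted phenol (C1 phenolic, C13 benzylic) is oxidised to a cyclohexadienone that receives its oxygen at C4, and a C13–O tether delivers C7 to C5 on the face of C13.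

## Logic of the disconnections

50 ⇒ 49. No skeletal bond is cut; the isopropylidene ketal on the C4/C13 diol of unit A and the tert-butyl ester on C12′ of unit B are added back. Both fall to the same acid, so one final operation suffices. The forward step must be short and cold, because the freed C13 hydroxyl can attack C7.

49 ⇒ 28 + 47. The ester bond C12–O13′ is cut, the only link between the halves. This gives two monomers of equal size. The acylation must touch only the primary hydroxyl of 47, and 28 must carry no free hydroxyl.

28 ⇒ 26 and 47 ⇒ 46. These are protecting-group disconnections to one fully masked monomer type in two mirror-image series (26 and 46). One sequence, run in both series, then serves both halves. The forward steps must remove the tert-butyl ester beside the ketal (26 → 28) and the ketal beside the tert-butyl ester (46 → 47).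

26 ⇒ 25 ⇒ 22 + 23. The lactone ring is opened at C10=C11 (metathesis retron) and then at O8–C9 (carboxylate alkylation). The whole C9–C10–C12 unit then comes from commercial 23, and the competition between five- and seven-membered lactonisation is avoided. The forward metathesis must engage an electron-poor 1,1-disubstituted alkene and needs dilution.

22 ⇒ 20. The methyl ester and the ketal are traded for the γ-lactone C7(=O)–O–C13. In that lactone the C7 carboxyl and the C13 hydroxyl protect each other through all earlier steps. The forward step must open a γ-lactone against its thermodynamic preference, which is done by trapping the diol as the ketal.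

20 ⇒ 19 ⇒ 18. The C11 vinyl carbon is taken back to the aldehyde and then to the primary alcohol. C11 has to be sp2 for metathesis, but an alkene would not survive the hydrogenation that sets C1, so C11 is carried as a hydroxymethyl group. That hydroxyl also serves as the directing group. The oxidation must not lead to a lactol, and the methylenation must not degrade the lactone.

18 ⇒ 17 ⇒ 14 + 15 ⇒ 12. The C1–H bond (hydrogenation), the C1–isopropenyl bond (cross-coupling) and the enol triflate are removed in turn. C1 is the former phenol carbon, so it arrives as a carbonyl. Hydrogen must enter C1 on the face of C11, against the steric bias, hence hydroxyl direction. The enolate must be formed on the C2 side only, hence conjugate reduction.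

12 ⇒ 9 + 10. The C6–C11 bond is cut; C6 is the α′ carbon of the enone and 10 supplies the single carbon. The electrophile must enter anti to C7.

9 ⇒ 7 ⇒ 6. The formyl carbon is added back to C7 and the silyl ether is removed. C7 has to come from the α-carbon of an aldehyde, so one carbon is excised afterwards. The cleavage must spare the enone.

6 ⇒ 5 ⇒ 4. The C5–C7 bond and the C4–O bond are cut. This removes the ring, three stereocentres and all chirality, and leads to the achiral 4. The forward step must choose between two enantiotopic enone arms.

46 ⇒ 45 ⇒ … ⇒ 29 ⇒ 5. The mirror-image series is traced back by the same disconnections to the achiral 5. One oxidation of 4 therefore feeds both series, and only the cyclisation catalyst differs. The forward step must select the other enone arm.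

4 ⇒ 3 ⇒ 1 + 2. The aldehyde is traced to a terminal alkene and the benzylic ether to 1 and 2. The para-hydroxybenzylic C–O bond ionises easily in acid, so the aldehyde is unveiled by neutral oxidative cleavage and not by hydrolysis of an acetal. Ozone must take the alkene before the phenol.

## Other disconnections considered

Alternative 1: The bonds C9–C10 and C10–C11 are cut, which removes C10 and contracts the oxepine to the trans-fused 2-methoxydihydropyran A1, with ring A, its four stereocentres and the diol ketal already in place. In the forward step dibromocarbene A2 adds to the enol ether C9=C11. The dibromocyclopropane A3 is then opened with AgOAc through an allyl cation that acetate captures at C9, giving the bromo-oxepine A4. In its favour, the seven-membered ring and a vinyl bromide at C10, a direct handle for C12 by alkoxycarbonylation, appear in one operation. Ring A is a spectator, so no alkene has to survive a hydrogenation. Against it here, C7 and C9 arrive as acetals and need an oxidation and a reduction, the epimer mixtures complicate handling, and the absolute configuration of A1 has to be secured separately for each antipode. On the oxepine ring this plan is the better one, since the chosen route spends steps 6, 10, 11, 13 and 14 on it. On the origin of chirality and on the C4 carbinol the chosen plan is stronger, because one achiral precursor gives either antipode by choice of catalyst. Overall step economy should be comparable.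

Alternative 2: The C1–isopropyl and C6–C11 bonds are cut, leading to cyclohex-2-en-1-one A5. In the forward step Cu(OTf)2 with a chiral phosphoramidite ligand catalyses the addition of diisopropylzinc A6 to A5, and the zinc enolate is alkylated by 23 trans to the new isopropyl group, giving ketone A7 with the carbonyl at C5. In its favour, two bonds and two stereocentres (C1, C6) are made in one catalytic step from commercial materials, and both antipodes follow from the ligand, which equals the chosen plan. The complete C9–C12 acrylate is present from the start and never meets a hydrogenation; on this point it is better than the chosen plan. Against it here, C7 must still be attached at C5, and C4 must be oxidised and quaternised with C13. That means two C–C bonds and two stereocentres set by substrate control next to an enolisable ketone and a reactive acrylate. These are exactly the centres that the chosen key step delivers. Secondary alkylzinc additions are also less dependable in enantioselectivity than primary ones. The early phase is shorter for this alternative, the late phase longer.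

Alternative 3: The bonds C6–C1, C2–C3 and C4=C5 are cut, so that ring A is assembled from 3-(benzyloxy)propanal A8, (E)-3-methyl-1-nitrobut-1-ene A9 and acrolein A10. In the forward step a diarylprolinol silyl ether mediates enamine addition of A8 to A9, iminium-activated addition of the nitronate to A10, and an intramolecular aldol condensation, giving cyclohexene carbaldehyde A11. In its favour, three C–C bonds, the carbocycle and the trans C1/C6 pair are formed in one pot, with C11 at the right oxidation level and C13 as the aldehyde. For isopropyl, C6 and C11 it is clearly the better plan, one step against steps 6 to 9 of the chosen route. Catalyst class and access to both antipodes are equal. Against it here, the nitro group at C2 is extraneous and must be removed by a radical step. The enal C4=C5 must also be converted into C4(OH)(C13) and C5(H)–C7 with facial control, again the centres that the chosen key step sets directly. A three-component cascade also delivers less material per run than a unimolecular cyclisation.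

Key step: step 3

Assumption: the (S)-configured catalyst is taken to select the enone arm that leads to 6; if the sense is the reverse, the catalysts of steps 3 and 16 are exchanged, since both antipodes are needed in any case.

Convention: locants are those of the target halves. Ring A is viewed with C1→C6 running clockwise; β is towards the viewer and α away. In series A (unit A antipode) C13, C7 and isopropyl are β and the C4 oxygen and C11 are α; in series B the reverse. Descriptors in names use the target locants.

Remark: the precursor 4 and the cyclisation product 6 agree with the connectivity of the target; with C13 and C7 cis and the hydroxyl trans, 6 has the C4 and C5 configuration of unit A.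

Remark: the oxidation of 4 is run once on the whole batch. The resulting solution of 5 is divided, one half being cyclised in step 3 and the other in step 16, so that 5 is made in one step only.

Step 1
Reactants: 1 4-hydroxybenzyl alcohol; 2 allyl alcohol
Product: 3 4-[(allyloxy)methyl]phenol
Conditions: sulfonic acid resin (H+ form, cat.), 2 (neat, excess), 40 °C
Reagents that add atoms: none
Why: Acid-catalysed etherification of a para-hydroxybenzylic alcohol through its stabilised benzylic cation (quinone methide); the large excess of 2 suppresses self-condensation and the phenol oxygen is not alkylated under acid.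

Step 2
Reactants: 3 4-[(allyloxy)methyl]phenol
Product: 4 2-[(4-hydroxybenzyl)oxy]acetaldehyde
Conditions: O3, CH2Cl2/MeOH (4:1), −78 °C, Sudan Red 7B end point; Me2S, −78 °C → rt
Reagents that add atoms: ozone ([O-][O+]=O)
Why: Ozonolysis of a terminal alkene with reductive work-up; the monosubstituted alkene reacts with ozone far faster than a para-alkylphenol, the indicator stops the gas flow at the end point, and no aqueous acid touches the acid-labile benzylic ether.

Step 3
Reactants: 4 2-[(4-hydroxybenzyl)oxy]acetaldehyde
Product: 6 cis-fused hydroxy enone aldehyde of series A (4S,5R; C7 epimers), via quinol 5 (not isolated)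
Conditions: PhI(OAc)2 (1.0 equiv), MeCN/H2O (4:1), 0 °C, on the whole batch of 4; the solution of 5 is halved; to one half (S)-α,α-diphenylprolinol trimethylsilyl ether (15 mol %), 0 °C → rt; the other half is used in parallel in step 16
Reagents that add atoms: water (O)
Why: PhI(OAc)2 binds the phenol oxygen and departs as PhI while water captures the incipient phenoxenium ion at the para carbon, which gives the achiral quinol 5 with the C4–O bond in place. The prolinol ether then condenses with the aldehyde to an E-enamine whose α-carbon (C7) adds to the β-carbon C5 of one enone in a 5-exo-trig Michael closure (ring C4–C13–O–C7–C5), and hydrolysis of the iminium ion returns the catalyst. The closest known reaction type is the one-pot oxidative dearomatisation of para-substituted phenols followed by amine-catalysed desymmetrising intramolecular Michael addition of a tethered aldehyde. C5 is fixed relative to C4 by the tether, because a five-membered ring across C4–C5 can only be cis-fused, so C7 enters on the face of C13 and anti to the hydroxyl. C4 becomes stereogenic only through the choice between the two enantiotopic enone arms, made by the bulky diphenyl(silyloxy)methyl group, which shields one face of the enamine. C7 is set by the same enamine face but is erased in step 5. The step needs oxidation of the phenol beside the aldehyde, which trivalent iodine leaves alone, and the amine is added only after the oxidant is consumed. The acetic acid released serves as co-catalyst for enamine turnover.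

Step 4
Reactants: 6 cis-fused hydroxy enone aldehyde of series A
Product: 7 C4 triethylsilyl ether of 6
Conditions: Et3SiOTf (1.2 equiv), 2,6-lutidine, CH2Cl2, −78 °C
Reagents that add atoms: triethylsilyl trifluoromethanesulfonate (CC[Si](CC)(CC)OS(=O)(=O)C(F)(F)F)
Why: Silyl triflate and a hindered pyridine silylate the tertiary alcohol; at −78 °C with this weak base neither the aldehyde nor the enone is enolised. The ether blocks later alkoxide chemistry at C4 (retro-aldol, acyl transfer, lactol formation).

Step 5
Reactants: 7 C4 triethylsilyl ether of 6
Product: 9 γ-lactone enone (4S,5S; C7(=O)–O–C13 lactone cis-fused at C4–C5), via piperidine enamine 8 (not isolated)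
Conditions: piperidine (1.1 equiv), MgSO4, CH2Cl2, rt; then O3, −78 °C, indicator end point; Me2S
Reagents that add atoms: ozone ([O-][O+]=O)
Why: Oxidative cleavage of the aldehyde-derived enamine C7=CH–N removes the formyl carbon as N-formylpiperidine and leaves C7 as the lactone carbonyl. The electron-rich enamine is attacked by ozone long before the electron-poor enone, and the amine does not add to the enone because C3 is neopentylic.

Step 6
Reactants: 9 γ-lactone enone; 10 formaldehyde
Product: 12 C6-(triethylsilyloxymethyl) enone lactone (4S,5S,6R; C11 α), via lithium aldolate 11 (not isolated)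
Conditions: LiN(iPr)2 (1.1 equiv), THF, −78 °C; CH2O (gas, from cracked paraformaldehyde); then Et3SiOTf (1.2 equiv), −78 °C
Reagents that add atoms: triethylsilyl trifluoromethanesulfonate (CC[Si](CC)(CC)OS(=O)(=O)C(F)(F)F)
Why: Kinetic α′-deprotonation of the enone (C4 is quaternary and the lactone α-hydrogen is less acidic) followed by aldol addition to monomeric formaldehyde. The electrophile enters C6 anti to the adjacent C7 substituent on the convex face of the cis-fused bicycle, which sets C6 trans to C5. Cold silylation of the aldolate forestalls acyl transfer from the lactone to the new alkoxide.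

Step 7
Reactants: 12 C6-(triethylsilyloxymethyl) enone lactone
Product: 14 C1 enol triflate (C1=C2; 4S,5S,6R), via lithium enolate 13 (not isolated)
Conditions: LiBH(sBu)3 (L-Selectride, 1.1 equiv), THF, −78 °C; then N-(5-chloropyridin-2-yl)triflimide, −78 → 0 °C
Reagents that add atoms: N-(5-chloropyridin-2-yl)bis(trifluoromethanesulfonyl)imide (O=S(=O)(N(c1ccc(Cl)cn1)S(=O)(=O)C(F)(F)F)C(F)(F)F)
Why: Conjugate hydride reduction of the β-unsubstituted enone generates the C1–C2 enolate regiospecifically, and O-triflation traps it. The branch at C6 disfavours 1,2-attack, and the lactone is inert at −78 °C.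

Step 8
Reactants: 14 C1 enol triflate; 15 isopropenylboronic acid pinacol ester
Product: 17 diene alcohol (C1 isopropenyl; C1=C2; free C11 hydroxyl; C4 silyl ether; 4S,5S,6S), via bis-silyl diene 16 (not isolated)
Conditions: Pd(dppf)Cl2 (5 mol %), K3PO4, THF/H2O, 45 °C; then PPTS, MeOH, rt
Reagents that add atoms: none
Why: Suzuki–Miyaura coupling of an alkenyl triflate with an alkenylboronate forms the C1–isopropenyl bond. Mild acidic methanolysis then removes the primary triethylsilyl ether while the hindered tertiary one stays.

Step 9
Reactants: 17 diene alcohol
Product: 18 saturated hydroxymethyl lactone (1R,4S,5S,6R; isopropyl β)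
Conditions: H2 (1 atm), [Ir(cod)(PCy3)(py)]PF6 (5 mol %), CH2Cl2, rt
Reagents that add atoms: none
Why: Hydroxyl-directed homogeneous hydrogenation: the cationic iridium centre binds the primary C11 hydroxyl (homoallylic to C1=C2) and delivers hydrogen to the α face. Hydrogen therefore enters C1 cis to C11 and the isopropyl group ends β, trans to C11 and cis-1,3 to C7. The isopropenyl alkene is reduced as well; lactone and silyl ether are untouched.

Step 10
Reactants: 18 saturated hydroxymethyl lactone
Product: 19 C11 aldehyde (1R,4S,5S,6R)
Conditions: Dess–Martin periodinane, NaHCO3, CH2Cl2, 0 °C → rt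
Reagents that add atoms: none
Why: Buffered periodinane oxidation of the primary alcohol; the C4 oxygen is silylated, so no bridged lactol can form and be over-oxidised. C6 is epimerisable but already holds the favoured equatorial orientation.

Step 11
Reactants: 19 C11 aldehyde
Product: 20 C6 vinyl lactone (1R,4S,5S,6R)
Conditions: Ph3PCH3Br, KN(SiMe3)2, THF, −78 → 0 °C
Reagents that add atoms: methyltriphenylphosphonium bromide (C[P+](c1ccccc1)(c1ccccc1)c1ccccc1.[Br-])
Why: Wittig methylenation with the non-stabilised ylide; at low temperature the ylide leaves the γ-lactone alone, and any base-induced equilibration at C6 returns the same trans isomer.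

Step 12
Reactants: 20 C6 vinyl lactone
Product: 22 methyl ester isopropylidene ketal (1R,4S,5S,6R), via hydroxy lactone 21 (not isolated)
Conditions: Me2C(OMe)2, MeOH, TsOH·H2O (10 mol %), 40 °C; Et3N quench
Reagents that add atoms: methanol (CO); 2,2-dimethoxypropane (COC(C)(C)OC)
Why: Acid-catalysed methanolysis of a β-hydroxy-γ-butyrolactone with ketalisation of the liberated 1,2-diol, the known way to hold such lactones open. The acidic methanol first cleaves the tertiary silyl ether, and ketal formation drains the unfavourable lactone/hydroxy ester equilibrium. The vinyl group and all stereocentres are unaffected.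

Step 13
Reactants: 22 methyl ester isopropylidene ketal; 23 tert-butyl 2-(bromomethyl)acrylate
Product: 25 diene ester (C7 ester of the 2-(tert-butoxycarbonyl)allyl alcohol; 1R,4S,5S,6R), via potassium carboxylate 24 (not isolated)
Conditions: KOSiMe3 (1.3 equiv), THF, 45 °C; then 23 (2 equiv), DMF, rt
Reagents that add atoms: none
Why: Anhydrous silanolate cleavage of the hindered methyl ester gives the potassium carboxylate, which is alkylated by the allylic bromide; direct and allylically transposed substitution lead to the same ester. No hydroxyl is free, so relactonisation is impossible.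

Step 14
Reactants: 25 diene ester
Product: 26 protected monomer of series A (isopropylidene ketal and tert-butyl ester; 1R,4S,5S,6S)
Conditions: RuCl2(H2IMes)(=CH-C6H4-2-OiPr) (second-generation Hoveyda–Grubbs catalyst, 10 mol %), toluene (0.003 M), 80 °C
Reagents that add atoms: none
Why: Ring-closing metathesis between the C6 vinyl group and the 2-(alkoxycarbonyl)allyl ester forms C10=C11 and the seven-membered lactone with loss of ethylene. The catalyst loads on the vinyl group, the trans-diequatorial C5/C6 substituents hold the alkenes close, and the ring alkene can only be cis, as required.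

Step 15
Reactants: 26 protected monomer of series A
Product: 28 unit A acid with the diol as isopropylidene ketal (1R,4S,5S,6S), via trimethylsilyl ester 27 (not isolated)
Conditions: Me3SiOTf, 2,6-lutidine, CH2Cl2, 0 °C → rt; then aqueous citrate buffer (pH 5)
Reagents that add atoms: none
Why: Silyl-triflate-mediated cleavage of the tert-butyl ester (O-silylation, loss of isobutene) under buffered aprotic conditions to which isopropylidene ketals are inert; the work-up hydrolyses the silyl ester.

Step 16
Reactants: 5 achiral quinol (the half of the solution set aside in step 3)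
Product: 29 cis-fused hydroxy enone aldehyde of series B (4R,5S; C7 epimers)
Conditions: (R)-α,α-diphenylprolinol trimethylsilyl ether (15 mol %), MeCN/H2O (4:1, with the AcOH and PhI left from step 3), 0 °C → rt
Reagents that add atoms: none
Why: Amine-catalysed desymmetrising intramolecular Michael addition, the mirror image of the cyclisation stage of step 3: the antipodal catalyst shields the opposite enamine face and so selects the other enantiotopic enone arm. The tether again enforces the cis ring fusion in the 5-exo-trig closure.

Step 17
Reactants: 29 cis-fused hydroxy enone aldehyde of series B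
Product: 30 C4 triethylsilyl ether of 29
Conditions: Et3SiOTf (1.2 equiv), 2,6-lutidine, CH2Cl2, −78 °C
Reagents that add atoms: triethylsilyl trifluoromethanesulfonate (CC[Si](CC)(CC)OS(=O)(=O)C(F)(F)F)
Why: Mirror image of step 4; silylation of the tertiary alcohol without enolisation.

Step 18
Reactants: 30 C4 triethylsilyl ether of 29
Product: 32 γ-lactone enone of series B (4R,5R), via piperidine enamine 31 (not isolated)
Conditions: piperidine (1.1 equiv), MgSO4, CH2Cl2, rt; then O3, −78 °C, indicator end point; Me2S
Reagents that add atoms: ozone ([O-][O+]=O)
Why: Mirror image of step 5; enamine ozonolysis excises the formyl carbon and leaves C7 as the lactone carbonyl.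

Step 19
Reactants: 32 γ-lactone enone of series B; 10 formaldehyde
Product: 34 C6-(triethylsilyloxymethyl) enone lactone of series B (4R,5R,6S), via lithium aldolate 33 (not isolated)
Conditions: LiN(iPr)2 (1.1 equiv), THF, −78 °C; CH2O (gas); then Et3SiOTf (1.2 equiv), −78 °C
Reagents that add atoms: triethylsilyl trifluoromethanesulfonate (CC[Si](CC)(CC)OS(=O)(=O)C(F)(F)F)
Why: Mirror image of step 6; aldol addition anti to C7 on the convex face sets C6.

Step 20
Reactants: 34 C6-(triethylsilyloxymethyl) enone lactone of series B
Product: 36 C1 enol triflate of series B (4R,5R,6S), via lithium enolate 35 (not isolated)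
Conditions: LiBH(sBu)3 (1.1 equiv), THF, −78 °C; then N-(5-chloropyridin-2-yl)triflimide, −78 → 0 °C
Reagents that add atoms: N-(5-chloropyridin-2-yl)bis(trifluoromethanesulfonyl)imide (O=S(=O)(N(c1ccc(Cl)cn1)S(=O)(=O)C(F)(F)F)C(F)(F)F)
Why: Mirror image of step 7; conjugate reduction and regiospecific enolate triflation.

Step 21
Reactants: 36 C1 enol triflate of series B; 15 isopropenylboronic acid pinacol ester
Product: 38 diene alcohol of series B (4R,5R,6R), via bis-silyl diene 37 (not isolated)
Conditions: Pd(dppf)Cl2 (5 mol %), K3PO4, THF/H2O, 45 °C; then PPTS, MeOH, rt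
Reagents that add atoms: none
Why: Mirror image of step 8; Suzuki–Miyaura coupling and selective loss of the primary silyl ether.

Step 22
Reactants: 38 diene alcohol of series B
Product: 39 saturated hydroxymethyl lactone of series B (1S,4R,5R,6S)
Conditions: H2 (1 atm), [Ir(cod)(PCy3)(py)]PF6 (5 mol %), CH2Cl2, rt
Reagents that add atoms: none
Why: Mirror image of step 9; the C11 hydroxyl directs hydrogen to its own face, which sets C1 trans to C11.

Step 23
Reactants: 39 saturated hydroxymethyl lactone of series B
Product: 40 C11 aldehyde of series B (1S,4R,5R,6S)
Conditions: Dess–Martin periodinane, NaHCO3, CH2Cl2, 0 °C → rt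
Reagents that add atoms: none
Why: Mirror image of step 10; buffered oxidation of the primary alcohol.

Step 24
Reactants: 40 C11 aldehyde of series B
Product: 41 C6 vinyl lactone of series B (1S,4R,5R,6S)
Conditions: Ph3PCH3Br, KN(SiMe3)2, THF, −78 → 0 °C
Reagents that add atoms: methyltriphenylphosphonium bromide (C[P+](c1ccccc1)(c1ccccc1)c1ccccc1.[Br-])
Why: Mirror image of step 11; Wittig methylenation.

Step 25
Reactants: 41 C6 vinyl lactone of series B
Product: 43 methyl ester isopropylidene ketal of series B (1S,4R,5R,6S), via hydroxy lactone 42 (not isolated)
Conditions: Me2C(OMe)2, MeOH, TsOH·H2O (10 mol %), 40 °C; Et3N quench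
Reagents that add atoms: methanol (CO); 2,2-dimethoxypropane (COC(C)(C)OC)
Why: Mirror image of step 12; methanolysis of the β-hydroxy-γ-lactone driven by ketalisation of the diol.

Step 26
Reactants: 43 methyl ester isopropylidene ketal of series B; 23 tert-butyl 2-(bromomethyl)acrylate
Product: 45 diene ester of series B (1S,4R,5R,6S), via potassium carboxylate 44 (not isolated)
Conditions: KOSiMe3 (1.3 equiv), THF, 45 °C; then 23 (2 equiv), DMF, rt
Reagents that add atoms: none
Why: Mirror image of step 13; silanolate ester cleavage and carboxylate alkylation.

Step 27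
Reactants: 45 diene ester of series B
Product: 46 protected monomer of series B (isopropylidene ketal and tert-butyl ester; 1S,4R,5R,6R)
Conditions: RuCl2(H2IMes)(=CH-C6H4-2-OiPr) (second-generation Hoveyda–Grubbs catalyst, 10 mol %), toluene (0.003 M), 80 °C
Reagents that add atoms: none
Why: Mirror image of step 14; ring-closing metathesis forms C10′=C11′ and the seven-membered lactone.

Step 28
Reactants: 46 protected monomer of series B
Product: 47 unit B diol tert-butyl ester (1S,4R,5R,6R)
Conditions: AcOH/THF/H2O (3:1:1), 35 °C
Reagents that add atoms: none
Why: Mild aqueous acid hydrolyses the isopropylidene ketal and leaves the tert-butyl ester and the lactone. The diol is used at once, because its primary hydroxyl lies 1,4 to the lactone carbonyl.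

Step 29
Reactants: 28 unit A acid with the diol as isopropylidene ketal; 47 unit B diol tert-butyl ester
Product: 49 protected dimer (unit A ketal; unit B tert-butyl ester), via mixed anhydride 48 (not isolated)
Conditions: 2,4,6-Cl3C6H2COCl, Et3N, THF, rt; then 47, DMAP, toluene, rt
Reagents that add atoms: none
Why: Yamaguchi esterification: the mixed anhydride of the unsaturated acid acylates the primary C13′ hydroxyl, while the tertiary C4′ hydroxyl is too hindered to react. 28 carries no free hydroxyl, so it cannot self-condense.

Step 30
Reactants: 49 protected dimer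
Product: 50 CNP0340505.1
Conditions: CF3CO2H/CH2Cl2 (1:4), H2O (5 equiv), 0 °C
Reagents that add atoms: none
Why: Acidolysis removes the tert-butyl ester of unit B as isobutene and the isopropylidene ketal of unit A in one operation. No stereocentre is touched, and low temperature and short exposure limit attack of the freed C13 hydroxyl on C7.

Compound list

1 | 4-hydroxybenzyl alcohol | OCc1ccc(O)cc1 | starting material
2 | allyl alcohol (prop-2-en-1-ol) | C=CCO | starting material
3 | 4-[(allyloxy)methyl]phenol | C=CCOCc1ccc(O)cc1 | intermediate
4 | 2-[(4-hydroxybenzyl)oxy]acetaldehyde | O=CCOCc1ccc(O)cc1 | intermediate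
5 | 4-hydroxy-4-[(2-oxoethoxy)methyl]cyclohexa-2,5-dien-1-one (achiral quinol; made in step 3 and used as its solution in steps 3 and 16) | O=CCOCC1(O)C=CC(=O)C=C1 | intermediate (not isolated)
6 | cis-fused 7a-hydroxy-5-oxo-1,3,3a,4,5,7a-hexahydro-2-benzofuran-3-carbaldehyde, series A (4S,5R; C13 and C7 β, hydroxyl α; formyl-bearing C7 unassigned) | O=C1C=C[C@@]2(O)COC(C=O)[C@H]2C1 | intermediate
7 | C4 triethylsilyl ether of 6 | O=C1C=C[C@@]2(O[Si](CC)(CC)CC)COC(C=O)[C@H]2C1 | intermediate
8 | piperidine enamine of 7 (C7=CH–N) | O=C1C=C[C@@]2(O[Si](CC)(CC)CC)COC(=CN3CCCCC3)[C@H]2C1 | intermediate (not isolated)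
9 | cis-3a-(triethylsilyloxy)-3a,7a-dihydro-2-benzofuran-1,6(3H,7H)-dione, series A (4S,5S; lactone C7(=O)–O–C13, enone C1(=O)–C2=C3) | O=C1C=C[C@@]2(O[Si](CC)(CC)CC)COC(=O)[C@H]2C1 | intermediate
10 | formaldehyde (gas, from paraformaldehyde) | C=O | starting material
11 | lithium aldolate of 9 and 10 (C6–CH2OLi, C11 α) | O=C1C=C[C@@]2(O[Si](CC)(CC)CC)COC(=O)[C@H]2[C@@H]1CO[Li] | intermediate (not isolated)
12 | 9 bearing a triethylsilyloxymethyl group at C6 (4S,5S,6R; C11 α, trans to C7) | O=C1C=C[C@@]2(O[Si](CC)(CC)CC)COC(=O)[C@H]2[C@@H]1CO[Si](CC)(CC)CC | intermediate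
13 | lithium C1–C2 enolate from conjugate reduction of 12 | [Li]OC1=CC[C@@]2(O[Si](CC)(CC)CC)COC(=O)[C@H]2[C@@H]1CO[Si](CC)(CC)CC | intermediate (not isolated)
14 | C1 enol triflate (C1=C2), bis-silyl γ-lactone (4S,5S,6R) | FC(F)(F)S(=O)(=O)OC1=CC[C@@]2(O[Si](CC)(CC)CC)COC(=O)[C@H]2[C@@H]1CO[Si](CC)(CC)CC | intermediate
15 | isopropenylboronic acid pinacol ester | CC(=C)B1OC(C)(C)C(C)(C)O1 | starting material
16 | C1-isopropenyl diene, bis-silyl γ-lactone | CC(=C)C1=CC[C@@]2(O[Si](CC)(CC)CC)COC(=O)[C@H]2[C@@H]1CO[Si](CC)(CC)CC | intermediate (not isolated)
17 | C1-isopropenyl diene with free C11 hydroxyl and C4 silyl ether (4S,5S,6S) | CC(=C)C1=CC[C@@]2(O[Si](CC)(CC)CC)COC(=O)[C@H]2[C@@H]1CO | intermediate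
18 | 7-(hydroxymethyl)-6-isopropyl-3a-(triethylsilyloxy)hexahydro-2-benzofuran-1(3H)-one, series A (1R,4S,5S,6R; isopropyl β, C11 α) | CC(C)[C@H]1CC[C@@]2(O[Si](CC)(CC)CC)COC(=O)[C@H]2[C@@H]1CO | intermediate
19 | C11 aldehyde from 18 (1R,4S,5S,6R) | CC(C)[C@H]1CC[C@@]2(O[Si](CC)(CC)CC)COC(=O)[C@H]2[C@@H]1C=O | intermediate
20 | C6 vinyl γ-lactone (1R,4S,5S,6R) | CC(C)[C@H]1CC[C@@]2(O[Si](CC)(CC)CC)COC(=O)[C@H]2[C@@H]1C=C | intermediate
21 | C4 hydroxy γ-lactone from 20 | CC(C)[C@H]1CC[C@@]2(O)COC(=O)[C@H]2[C@@H]1C=C | intermediate (not isolated)
22 | methyl 7-ethenyl-8-isopropyl-2,2-dimethyl-1,3-dioxaspiro[4.5]decane-6-carboxylate, series A (target locants 1R,4S,5S,6R) | CC(C)[C@H]1CC[C@@]2(COC(C)(C)O2)[C@@H](C(=O)OC)[C@@H]1C=C | intermediate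
23 | tert-butyl 2-(bromomethyl)acrylate | C=C(CBr)C(=O)OC(C)(C)C | starting material
24 | potassium carboxylate from 22 | CC(C)[C@H]1CC[C@@]2(COC(C)(C)O2)[C@@H](C(=O)[O-])[C@@H]1C=C.[K+] | intermediate (not isolated)
25 | 2-(tert-butoxycarbonyl)allyl ester of the acid of 22 (diene ester, series A) | CC(C)[C@H]1CC[C@@]2(COC(C)(C)O2)[C@@H](C(=O)OCC(=C)C(=O)OC(C)(C)C)[C@@H]1C=C | intermediate
26 | protected monomer, series A: seven-membered lactone, C12 tert-butyl ester, C4/C13 isopropylidene ketal (1R,4S,5S,6S) | CC(C)[C@H]1CC[C@@]3(COC(C)(C)O3)[C@H]2C(=O)OCC(C(=O)OC(C)(C)C)=C[C@H]12 | intermediate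
27 | C12 trimethylsilyl ester of 28 | CC(C)[C@H]1CC[C@@]3(COC(C)(C)O3)[C@H]2C(=O)OCC(C(=O)O[Si](C)(C)C)=C[C@H]12 | intermediate (not isolated)
28 | unit A acid, diol as isopropylidene ketal (1R,4S,5S,6S) | CC(C)[C@H]1CC[C@@]3(COC(C)(C)O3)[C@H]2C(=O)OCC(C(=O)O)=C[C@H]12 | intermediate
29 | enantiomer of 6 (series B; 4R,5S) | O=C1C=C[C@]2(O)COC(C=O)[C@@H]2C1 | intermediate
30 | enantiomer of 7 | O=C1C=C[C@]2(O[Si](CC)(CC)CC)COC(C=O)[C@@H]2C1 | intermediate
31 | enantiomer of 8 | O=C1C=C[C@]2(O[Si](CC)(CC)CC)COC(=CN3CCCCC3)[C@@H]2C1 | intermediate (not isolated)
32 | enantiomer of 9 (4R,5R) | O=C1C=C[C@]2(O[Si](CC)(CC)CC)COC(=O)[C@@H]2C1 | intermediate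
33 | enantiomer of 11 | O=C1C=C[C@]2(O[Si](CC)(CC)CC)COC(=O)[C@@H]2[C@H]1CO[Li] | intermediate (not isolated)
34 | enantiomer of 12 (4R,5R,6S) | O=C1C=C[C@]2(O[Si](CC)(CC)CC)COC(=O)[C@@H]2[C@H]1CO[Si](CC)(CC)CC | intermediate
35 | enantiomer of 13 | [Li]OC1=CC[C@]2(O[Si](CC)(CC)CC)COC(=O)[C@@H]2[C@H]1CO[Si](CC)(CC)CC | intermediate (not isolated)
36 | enantiomer of 14 | FC(F)(F)S(=O)(=O)OC1=CC[C@]2(O[Si](CC)(CC)CC)COC(=O)[C@@H]2[C@H]1CO[Si](CC)(CC)CC | intermediate
37 | enantiomer of 16 | CC(=C)C1=CC[C@]2(O[Si](CC)(CC)CC)COC(=O)[C@@H]2[C@H]1CO[Si](CC)(CC)CC | intermediate (not isolated)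
38 | enantiomer of 17 (4R,5R,6R) | CC(=C)C1=CC[C@]2(O[Si](CC)(CC)CC)COC(=O)[C@@H]2[C@H]1CO | intermediate
39 | enantiomer of 18 (1S,4R,5R,6S) | CC(C)[C@@H]1CC[C@]2(O[Si](CC)(CC)CC)COC(=O)[C@@H]2[C@H]1CO | intermediate
40 | enantiomer of 19 | CC(C)[C@@H]1CC[C@]2(O[Si](CC)(CC)CC)COC(=O)[C@@H]2[C@H]1C=O | intermediate
41 | enantiomer of 20 | CC(C)[C@@H]1CC[C@]2(O[Si](CC)(CC)CC)COC(=O)[C@@H]2[C@H]1C=C | intermediate
42 | enantiomer of 21 | CC(C)[C@@H]1CC[C@]2(O)COC(=O)[C@@H]2[C@H]1C=C | intermediate (not isolated)
43 | enantiomer of 22 | CC(C)[C@@H]1CC[C@]2(COC(C)(C)O2)[C@H](C(=O)OC)[C@H]1C=C | intermediate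
44 | enantiomer of 24 | CC(C)[C@@H]1CC[C@]2(COC(C)(C)O2)[C@H](C(=O)[O-])[C@H]1C=C.[K+] | intermediate (not isolated)
45 | enantiomer of 25 | CC(C)[C@@H]1CC[C@]2(COC(C)(C)O2)[C@H](C(=O)OCC(=C)C(=O)OC(C)(C)C)[C@H]1C=C | intermediate
46 | protected monomer, series B, enantiomer of 26 (1S,4R,5R,6R) | CC(C)[C@@H]1CC[C@]3(COC(C)(C)O3)[C@@H]2C(=O)OCC(C(=O)OC(C)(C)C)=C[C@@H]12 | intermediate
47 | unit B diol tert-butyl ester: free C4′ and C13′ hydroxyls, seven-membered lactone (1S,4R,5R,6R) | CC(C)[C@@H]1CC[C@](O)(CO)[C@@H]2C(=O)OCC(C(=O)OC(C)(C)C)=C[C@@H]12 | intermediate
48 | mixed anhydride of 28 with 2,4,6-trichlorobenzoic acid | CC(C)[C@H]1CC[C@@]3(COC(C)(C)O3)[C@H]2C(=O)OCC(C(=O)OC(=O)c4c(Cl)cc(Cl)cc4Cl)=C[C@H]12 | intermediate (not isolated)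
49 | protected dimer: C12 of unit A esterified with O13′ of unit B; unit A diol as isopropylidene ketal, unit B acid as tert-butyl ester | CC(C)[C@H]1CC[C@@]5(COC(C)(C)O5)[C@H]2C(=O)OCC(C(=O)OC[C@@]3(O)CC[C@@H](C(C)C)[C@@H]4C=C(C(=O)OC(C)(C)C)COC(=O)[C@H]43)=C[C@H]12 | intermediate
50 | CNP0340505.1 (unit A 1R,4S,5S,6S; unit B 1′S,4′R,5′R,6′R) | CC(C)[C@H]1CC[C@@](O)(CO)[C@H]2C(=O)OCC(C(=O)OC[C@@]3(O)CC[C@@H](C(C)C)[C@@H]4C=C(C(=O)O)COC(=O)[C@H]43)=C[C@H]12 | target

Total step count: 30. Steps 1 and 2 and the oxidation stage of step 3 are common, steps 3–15 build series A, steps 16–28 build series B, and steps 29–30 join the halves.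

Longest linear sequence: 18 steps (1, 2, 3, 16–28, 29, 30). Step 3 counts on this line because the quinol 5 consumed in step 16 is generated there. The series A line (1–15, 29, 30) has 17 steps.

Least certain steps

Step 3 (and the cyclisation of step 16). The choice between the enantiotopic enone arms may be incomplete, or the cyclisation may stall. The aldehyde of 5 can be tied up as hydrate or as hemiacetal with the new C4 hydroxyl, and residual oxidant can destroy the amine. Fallback: starting from 5, the whole solution is cyclised with achiral pyrrolidine, which gives 6 and 29 together as the racemate. The racemate is carried through the silylation and the enamine ozonolysis of steps 4 and 5. The products 9 and 32, which no longer hold the undefined C7 centre, are then separated by preparative chromatography on a chiral stationary phase. Because both antipodes are required, nothing is discarded, and the route is rejoined at 9 and at 32. No new compound is involved.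

Step 7 (mirror: step 20). Hydride may attack the carbonyl instead of C3, because C3 lies next to the quaternary C4; that would give allylic alcohols and no enolate. Fallback: starting from 12, the C2=C3 bond is hydrogenated (H2, RhCl(PPh3)3) to the saturated keto lactone F1. Kinetic deprotonation with KN(SiMe3)2 at −78 °C on the less substituted C2 side and triflation with the same triflimide then return the route to 14. In the mirror series the detour runs from 34 through the enantiomeric saturated keto lactone F2 to 36.

Step 9 (mirror: step 22). Facial selectivity may be poor if the lactone carbonyl or plain steric approach competes with the C11 hydroxyl for the catalyst; this would give the C1 epimer, which cannot be corrected later. Fallback: starting from 17, a radical hydrogenation by hydrogen-atom transfer (Mn(dpm)3, PhSiH3, tBuOOH, iPrOH) replaces the directed delivery. The tertiary C1 radical should be quenched to the thermodynamically preferred equatorial isopropyl isomer, and the route is rejoined at 18 (from 38 to 39 in the mirror series). No new compound is involved.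

Step 12 (mirror: step 25). The opening may stop short, either because the tertiary silyl ether resists methanolysis or because the lactone/hydroxy ester equilibrium is not drained fast enough by ketalisation. Fallback: starting from 20, Bu4NF/AcOH gives 21, and LiOH in THF/H2O opens it to the lithium hydroxy carboxylate F3. F3 is alkylated in DMF with 23 to the diol diene ester F4, which is ketalised at once with 2-methoxypropene and PPTS at −20 °C, rejoining the route at 25. In the mirror series the detour runs from 41 through 42, the lithium hydroxy carboxylate F5 and the diol diene ester F6 to 45.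

Step 14 (mirror: step 27). Ring closure may be slow and give way to oligomerisation, because the electron-poor 1,1-disubstituted alkene is a reluctant metathesis partner. Fallback: the seven-membered ring is closed at O8–C9 instead. Starting from 19, tert-butyl propiolate hydroaluminated with iBu2AlH/N-methylmorpholine N-oxide adds to the aldehyde to give the allylic alcohol F7. N-Bromosuccinimide/Me2S converts F7 with allylic transposition into the (Z)-allylic bromide F8. The conditions of step 12 then give the bromo methyl ester ketal F9. Me3SnOH (ClCH2CH2Cl, 80 °C) frees the acid, and Cs2CO3 in dilute DMF closes the lactone by 7-exo-tet displacement of bromide, rejoining the route at 26. In the mirror series the detour runs from 40 through the allylic alcohol F10, the (Z)-allylic bromide F11 and the bromo methyl ester ketal F12 to 46.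

Step 28. The lactone may contract: the liberated C13′ hydroxyl can attack C7′ under the acidic conditions to give the cis-fused γ-lactone. The same hazard exists briefly in steps 29 and 30. Fallback: the interunit ester is made before the seven-membered lactone of unit B exists. Starting from 41, desilylation gives 42 and LiOH the lithium hydroxy carboxylate F5, which is alkylated with 23 to the diol diene ester F6. The primary hydroxyl of F6 is acylated at once with the mixed anhydride 48 to the seco-dimer diene F13, and ring-closing metathesis under the conditions of step 27 rejoins the route at 49.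

## Further compounds

F0 | step 3 | none | none
F1 | step 7 | saturated keto lactone (12 with C2–C3 reduced) | O=C1CC[C@@]2(O[Si](CC)(CC)CC)COC(=O)[C@H]2[C@@H]1CO[Si](CC)(CC)CC
F2 | step 20 | enantiomer of F1 | O=C1CC[C@]2(O[Si](CC)(CC)CC)COC(=O)[C@@H]2[C@H]1CO[Si](CC)(CC)CC
F0 | step 9 | none | none
F3 | step 12 | lithium hydroxy carboxylate (ring-opened 21) | CC(C)[C@H]1CC[C@@](O)(CO)[C@@H](C(=O)[O-])[C@@H]1C=C.[Li+]
F4 | step 12 | diol diene ester (25 without the ketal) | CC(C)[C@H]1CC[C@@](O)(CO)[C@@H](C(=O)OCC(=C)C(=O)OC(C)(C)C)[C@@H]1C=C
F5 | step 25 | enantiomer of F3 | CC(C)[C@@H]1CC[C@](O)(CO)[C@H](C(=O)[O-])[C@H]1C=C.[Li+]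
F6 | step 25 | enantiomer of F4 | CC(C)[C@@H]1CC[C@](O)(CO)[C@H](C(=O)OCC(=C)C(=O)OC(C)(C)C)[C@H]1C=C
F7 | step 14 | allylic alcohol: C11 carbinol bearing the 1-(tert-butoxycarbonyl)vinyl group, silyl γ-lactone (C11 epimers) | CC(C)[C@H]1CC[C@@]2(O[Si](CC)(CC)CC)COC(=O)[C@H]2[C@@H]1C(O)C(=C)C(=O)OC(C)(C)C
F8 | step 14 | (Z)-allylic bromide: C11H=C10(CH2Br)CO2tBu, silyl γ-lactone | CC(C)[C@H]1CC[C@@]2(O[Si](CC)(CC)CC)COC(=O)[C@H]2[C@@H]1/C=C(\CBr)C(=O)OC(C)(C)C
F9 | step 14 | (Z)-allylic bromide methyl ester isopropylidene ketal | CC(C)[C@H]1CC[C@@]2(COC(C)(C)O2)[C@@H](C(=O)OC)[C@@H]1/C=C(\CBr)C(=O)OC(C)(C)C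
F10 | step 27 | enantiomer of F7 | CC(C)[C@@H]1CC[C@]2(O[Si](CC)(CC)CC)COC(=O)[C@@H]2[C@H]1C(O)C(=C)C(=O)OC(C)(C)C
F11 | step 27 | enantiomer of F8 | CC(C)[C@@H]1CC[C@]2(O[Si](CC)(CC)CC)COC(=O)[C@@H]2[C@H]1/C=C(\CBr)C(=O)OC(C)(C)C
F12 | step 27 | enantiomer of F9 | CC(C)[C@@H]1CC[C@]2(COC(C)(C)O2)[C@H](C(=O)OC)[C@H]1/C=C(\CBr)C(=O)OC(C)(C)C
F13 | step 28 | seco-dimer diene: F6 acylated at O13′ by the acid 28 | CC(C)[C@H]1CC[C@@]5(COC(C)(C)O5)[C@H]2C(=O)OCC(C(=O)OC[C@@]3(O)CC[C@@H](C(C)C)[C@H](C=C)[C@H]3C(=O)OCC(=C)C(=O)OC(C)(C)C)=C[C@H]12
A1 | alternative 1 | trans-fused 2-methoxydihydropyran with the diol as isopropylidene ketal (enol ether C9=C11) | CC(C)[C@H]1CC[C@@]3(COC(C)(C)O3)[C@H]2C(OC)OC=C[C@H]12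
A2 | alternative 1 | dibromocarbene | Br[C]Br
A3 | alternative 1 | dibromocyclopropane adduct of A1 | CC(C)[C@H]1CC[C@@]3(COC(C)(C)O3)[C@H]2C(OC)OC4C(Br)(Br)C4[C@H]12
A4 | alternative 1 | 3-bromo-oxepine with acetoxy acetal at C9 and methyl acetal at C7 | CC(C)[C@H]1CC[C@@]3(COC(C)(C)O3)[C@H]2C(OC)OC(OC(C)=O)C(Br)=C[C@H]12
A5 | alternative 2 | cyclohex-2-en-1-one | O=C1C=CCCC1
A6 | alternative 2 | diisopropylzinc | CC(C)[Zn]C(C)C
A7 | alternative 2 | trans-2-[2-(tert-butoxycarbonyl)allyl]-3-isopropylcyclohexanone | CC(C)[C@H]1CCCC(=O)[C@@H]1CC(=C)C(=O)OC(C)(C)C
A8 | alternative 3 | 3-(benzyloxy)propanal | O=CCCOCc1ccccc1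
A9 | alternative 3 | (E)-3-methyl-1-nitrobut-1-ene | CC(C)/C=C/[N+](=O)[O-]
A10 | alternative 3 | acrolein | C=CC=O
A11 | alternative 3 | 3-(benzyloxymethyl)-4-isopropyl-5-nitrocyclohex-1-ene-1-carbaldehyde | CC(C)[C@H]1[C@H]([N+](=O)[O-])CC(C=O)=C[C@@H]1COCc2ccccc2
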